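Everything rests on breaking the C6–C10 bond of the seven-membered ring (C2, C3, C4, C5, C6, C10, C11). The key step exploits the fact that in this ring the three-carbon unit C2–C3–C4 is flanked by the C11 carbonyl carbon and by ring-fusion atom C5, while quaternary C6 is shared with the five-membered ring: C2–C3–C4 can be folded back into a cyclopropane carrying a 1-siloxyvinyl arm (C10=C11) and a cyclopentenyl arm (C5=C6). Heating this cis-divinylcyclopropane (Cope rearrangement) closes the seven-membered ring, creates quaternary C6 and delivers the C11 enol ether beside the C2 methyl in one operation. In precursor 14 the five-membered ring C5–C9, with the C9 oxygen and isopropyl group, comes unchanged from (S)-terpinen-4-ol.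

Key step: step 11

Numbering used for all compounds: C1 methyl on C2; C2=C3 enone alkene; C4 carbinol; C5 ring-fusion CH; C6 quaternary carbon with its methyl; C7, C8 ring CH2; C9 carbon with the ester oxygen and isopropyl; C10 CH2; C11 ketone. Cp′ = (5R)-2-methyl-5-(propan-2-yl)-5-(triethylsilyloxy)cyclopent-1-en-1-yl.

Assumption: the (4R,5R)-dioxaborolane is taken to deliver CH2 to the alkene face that gives 10, as it does for simple Z- and trisubstituted allylic alcohols; if the sense were opposite, the (4S,5S)-ligand would be used with no other change.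

Step 1
Reactants: 1 (S)-terpinen-4-ol
Product: 2 triethyl{[(1S)-4-methyl-1-(propan-2-yl)cyclohex-3-en-1-yl]oxy}silane
Conditions: TESOTf, 2,6-lutidine, CH2Cl2, 0 °C
Reagents that add atoms: triethylsilyl trifluoromethanesulfonate, CC[Si](CC)(CC)OS(=O)(=O)C(F)(F)F
Why: Silylation with a silyl triflate and a hindered pyridine base protects the hindered tertiary alcohol (future C9–O) without touching the stereocentre or the alkene.

Step 2
Reactants: 2 triethylsilyl ether of terpinen-4-ol
Product: 4 (3S)-6-oxo-3-(propan-2-yl)-3-(triethylsilyloxy)heptanal, via secondary ozonide 3 (not isolated)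
Conditions: O3, CH2Cl2, −78 °C; then PPh3, −78 °C → rt
Reagents that add atoms: ozone, [O-][O+]=O
Why: Ozonolysis with reductive work-up cleaves the only alkene to the methyl ketone (future C6) and the aldehyde (future C4) and leaves the silyl ether alone.

Step 3
Reactants: 4 keto aldehyde
Product: 6 (5R)-2-methyl-5-(propan-2-yl)-5-(triethylsilyloxy)cyclopent-1-ene-1-carbaldehyde, via aldol adduct 5 (not isolated)
Conditions: piperidine (0.3 equiv), AcOH (0.3 equiv), PhMe, 4 Å sieves, 70 °C
Reagents that add atoms: none
Why: Amine–acid catalysed intramolecular aldol condensation, in which the enamine of the aldehyde adds to the methyl ketone (five-membered ring, C5–C6 bond) and dehydration gives the conjugated enal, the usual outcome for 6-oxoheptanals; the weakly basic buffer should spare the β-siloxy group.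

Step 4
Reactants: 6 cyclopentenecarbaldehyde; 7 ethyl 2-[bis(2,2,2-trifluoroethoxy)phosphoryl]propanoate
Product: 8 ethyl (2Z)-2-methyl-3-Cp′-prop-2-enoate
Conditions: KN(SiMe3)2, 18-crown-6, THF, −78 °C; then 6, −78 → −40 °C
Reagents that add atoms: none
Why: Still–Gennari variant of the Horner–Wadsworth–Emmons olefination, in which the trifluoroethyl phosphonate with a dissociated potassium counter-ion eliminates from the kinetic adduct and should give the Z-trisubstituted enoate, placing the future C11 cis to the cyclopentene.

Step 5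
Reactants: 8 Z-enoate
Product: 9 (2Z)-2-methyl-3-Cp′-prop-2-en-1-ol
Conditions: i-Bu2AlH (2.5 equiv), CH2Cl2, −78 °C; aqueous potassium sodium tartrate
Reagents that add atoms: none
Why: 1,2-Reduction of the unsaturated ester by the aluminium hydride at low temperature gives the allylic alcohol with the alkene geometry and the silyl ether intact.

Step 6
Reactants: 9 Z-allylic alcohol
Product: 10 [(1S,2R)-1-methyl-2-Cp′-cyclopropyl]methanol (CH2OH and Cp′ cis)
Conditions: Zn(CH2I)2·DME (from Et2Zn, CH2I2, DME), (4R,5R)-2-butyl-N,N,N′,N′-tetramethyl-1,3,2-dioxaborolane-4,5-dicarboxamide (1.2 equiv), CH2Cl2, −10 °C → rt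
Reagents that add atoms: diiodomethane, ICI
Why: Charette asymmetric Simmons–Smith cyclopropanation, in which the zinc alkoxide–dioxaborolane complex delivers the carbenoid only to the allylic alkene, syn-stereospecifically (CH2OH and Cp′ stay cis) and to the face chosen by the tartramide ligand, so both cyclopropane centres (C2, C4) are set by reagent control while the tetrasubstituted ring alkene, having no directing group, stays untouched.

Step 7
Reactants: 10 cyclopropylmethanol
Product: 11 (1S,2S)-1-methyl-2-Cp′-cyclopropane-1-carbaldehyde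
Conditions: Dess–Martin periodinane, CH2Cl2, 0 °C → rt
Reagents that add atoms: none
Why: Dess–Martin oxidation under neutral conditions; the aldehyde cannot epimerise because its α-carbon (C2) is quaternary, and valence isomerisation to a dihydrooxepine would require bonding to the fully substituted C6.

Step 8
Reactants: 11 cyclopropane aldehyde
Product: 12 1-[(1S,2R)-1-methyl-2-Cp′-cyclopropyl]ethan-1-ol (both carbinol epimers)
Conditions: MeMgBr, THF, −78 → 0 °C
Reagents that add atoms: methylmagnesium bromide, C[Mg]Br
Why: Grignard addition to the aldehyde introduces C10; the new carbinol centre is of no consequence because it is oxidised in the next step.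

Step 9
Reactants: 12 secondary alcohol
Product: 13 1-[(1S,2S)-1-methyl-2-Cp′-cyclopropyl]ethan-1-one
Conditions: Dess–Martin periodinane, CH2Cl2, 0 °C → rt
Reagents that add atoms: none
Why: Dess–Martin oxidation gives the methyl ketone, whose ring-side α-carbon is quaternary, so the cis-cyclopropane stays configurationally fixed.

Step 10
Reactants: 13 methyl ketone
Product: 14 tert-butyldimethyl({1-[(1S,2R)-1-methyl-2-Cp′-cyclopropyl]ethenyl}oxy)silane (siloxyvinyl and Cp′ cis)
Conditions: TBSOTf, Et3N, CH2Cl2, −78 → 0 °C
Reagents that add atoms: tert-butyldimethylsilyl trifluoromethanesulfonate, CC(C)(C)[Si](C)(C)OS(=O)(=O)C(F)(F)F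
Why: Soft enolisation and O-silylation with silyl triflate and amine; the methyl group is the only enolisable position, so the 1-siloxyvinyl group forms regiospecifically, and the temperature stays below that of the rearrangement.

Step 11
Reactants: 14 cis-divinylcyclopropane
Product: 15 hydroazulene diene, tert-butyl{[(3R,8aR)-6,8a-dimethyl-3-(propan-2-yl)-3-(triethylsilyloxy)-1,2,3,5,8,8a-hexahydroazulen-7-yl]oxy}dimethylsilane (C11 silyl enol ether C11=C2, alkene C4=C5)
Conditions: PhMe (0.02 M, degassed), Et3N (trace), base-washed sealed tube, 120–140 °C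
Reagents that add atoms: none
Why: A thermal [3,3]-sigmatropic (Cope) shift passes through a boat-like six-centre transition state with both alkenyl groups lying over the three-membered ring: the C2–C4 σ bond breaks while C10 bonds to C6 and the π bonds move to C11=C2 and C4=C5, driven by release of cyclopropane strain. The closest known reaction type is the divinylcyclopropane-to-cycloheptadiene rearrangement of 2-siloxyvinyl cyclopropanes bearing a cycloalkenyl partner, including cases that create a methyl-bearing angular quaternary carbon. The seven-membered ring (C2, C3, C4, C5, C6, C10, C11) is closed by this single suprafacial bond between the two alkene termini, a pericyclic four-atom expansion of the three-membered ring and not a nucleophilic closure. The only new stereocentre, quaternary C6, is controlled by the cyclopropane configuration from step 6: with the cyclopentene folded over the ring, C10 can reach only the face of C5=C6 that carries the C9 isopropyl group, whatever the C9 substituents would prefer. The step needs the cis relationship of the two alkenyl groups and survival of both silyl ethers at the temperature demanded by the inward-pointing C6 methyl; the Z-olefin origin and the non-epimerisable quaternary C2 secure the first, and neutral, acid-free conditions the second.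

Step 12
Reactants: 15 hydroazulene diene
Product: 17 (3R,3aS,4S,8aR)-7-(tert-butyldimethylsilyloxy)-6,8a-dimethyl-3-(propan-2-yl)-3-(triethylsilyloxy)-1,2,3,3a,4,5,8,8a-octahydroazulen-4-ol (C4 alcohol), via C4 alkylborane 16 (not isolated)
Conditions: BH3·THF, THF, 0 °C → rt; then NaBO3·4H2O, H2O, rt
Reagents that add atoms: sodium perborate (NaBO3·4H2O), [Na+].[O-]OB=O
Why: Hydroboration–oxidation, in which borane adds syn with boron on the less substituted C4 and hydrogen on C5 from the face opposite the angular C6 methyl and the C9 siloxy group (the attacked face carries only the C9 isopropyl, which can turn its C–H inward), sets C5–H trans to the methyl and C4–O cis to C5–H; the tetrasubstituted enol ether should react more slowly, and perborate oxidation (retention at C4) spares both silyl groups.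

Step 13
Reactants: 17 C4 alcohol
Product: 18 C4 tert-butyldimethylsilyl ether of 17 (C9 OTES and C11 enol ether unchanged)
Conditions: TBSOTf, 2,6-lutidine, CH2Cl2, −78 → 0 °C
Reagents that add atoms: tert-butyldimethylsilyl trifluoromethanesulfonate, CC(C)(C)[Si](C)(C)OS(=O)(=O)C(F)(F)F
Why: Silyl triflate silylation reaches the crowded secondary alcohol, and the buffered conditions leave the enol ether and the tertiary silyl ether alone.

Step 14
Reactants: 18 bis-silyl ether enol ether
Product: 19 (3R,3aS,4S,8aR)-4-(tert-butyldimethylsilyloxy)-6,8a-dimethyl-3-(propan-2-yl)-3-(triethylsilyloxy)-2,3,3a,4,8,8a-hexahydroazulen-7(1H)-one (C2=C3 enone)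
Conditions: Pd(OAc)2 (1.2 equiv), DMSO, 50 °C
Reagents that add atoms: none
Why: Saegusa–Ito oxidation, in which the silyl enol ether gives a divalent palladium enolate at C2 and β-hydride elimination towards the ring C3–H should give the conjugated C2=C3 enone and zerovalent palladium; no isomer can form on the C10 side because C6 is quaternary.

Step 15
Reactants: 19 silylated enone
Product: 20 C9 tertiary alcohol (C4 OTBS kept)
Conditions: HF·pyridine, pyridine, THF, 0 °C → rt
Reagents that add atoms: none
Why: Fluoride-mediated desilylation should take the triethylsilyl group, whose silicon is far less shielded, before the tert-butyldimethylsilyl ether on the crowded secondary C4 oxygen, and the buffered acidic medium avoids base-induced chemistry of the enone.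

Step 16
Reactants: 21 4-hydroxybenzoic acid
Product: 23 4-(tert-butyldimethylsilyloxy)benzoic acid, via bis-silylated acid 22 (not isolated)
Conditions: TBSCl (2.3 equiv), imidazole, DMF, rt; then AcOH/THF/H2O, rt
Reagents that add atoms: tert-butyldimethylsilyl chloride, CC(C)(C)[Si](C)(C)Cl
Why: Exhaustive silylation followed by selective hydrolysis of the labile silyl ester leaves the phenol protected as its silyl ether.

Step 17
Reactants: 23 4-(tert-butyldimethylsilyloxy)benzoic acid
Product: 24 4-(tert-butyldimethylsilyloxy)benzoyl chloride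
Conditions: (COCl)2, DMF (cat.), CH2Cl2, 0 °C → rt; evaporate, use crude
Reagents that add atoms: oxalyl chloride, O=C(Cl)C(=O)Cl
Why: Acid chloride formation through the chloroiminium (Vilsmeier-type) catalyst; the aryl silyl ether tolerates the anhydrous conditions.

Step 18
Reactants: 20 C9 tertiary alcohol; 24 acid chloride
Product: 26 C9 4-(tert-butyldimethylsilyloxy)benzoate with C4 OTBS, via lithium alkoxide 25 (not isolated)
Conditions: LiN(SiMe3)2 (1.05 equiv), THF, −78 °C; then 24, −78 → 0 °C
Reagents that add atoms: none
Why: O-Acylation of a lithium alkoxide, the standard way to esterify hindered tertiary alcohols: one equivalent of amide base at −78 °C should remove the hydroxyl proton before any C–H of the enone, and the low temperature and lithium counter-ion should hold back migration of the C4 silyl group.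

Step 19
Reactants: 26 doubly silylated ester
Product: 27 target, (3R,3aS,4S,8aR)-4-hydroxy-6,8a-dimethyl-7-oxo-3-(propan-2-yl)-1,2,3,3a,4,7,8,8a-octahydroazulen-3-yl 4-hydroxybenzoate
Conditions: Bu4NF, AcOH (1:1), THF, 0 °C → rt
Reagents that add atoms: none
Why: Buffered fluoride desilylation removes the aryl and the secondary silyl ethers under near-neutral conditions, so the tertiary ester should not migrate to the neighbouring C4 hydroxyl.

Compound list
1 | (S)-terpinen-4-ol | CC1=CC[C@](O)(C(C)C)CC1 | starting material
2 | triethyl{[(1S)-4-methyl-1-(propan-2-yl)cyclohex-3-en-1-yl]oxy}silane | CC1=CC[C@](O[Si](CC)(CC)CC)(C(C)C)CC1 | intermediate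
3 | secondary ozonide of 2 (both bridgehead configurations) | CC12CC[C@@](O[Si](CC)(CC)CC)(C(C)C)CC(OO1)O2 | intermediate (not isolated)
4 | (3S)-6-oxo-3-(propan-2-yl)-3-(triethylsilyloxy)heptanal | O=CC[C@](O[Si](CC)(CC)CC)(C(C)C)CCC(C)=O | intermediate
5 | aldol adduct, 2-hydroxy-2-methyl-5-(propan-2-yl)-5-(triethylsilyloxy)cyclopentane-1-carbaldehyde (mixture at the two new centres) | O=CC1C(C)(O)CC[C@@]1(O[Si](CC)(CC)CC)C(C)C | intermediate (not isolated)
6 | (5R)-2-methyl-5-(propan-2-yl)-5-(triethylsilyloxy)cyclopent-1-ene-1-carbaldehyde | O=CC1=C(C)CC[C@@]1(O[Si](CC)(CC)CC)C(C)C | intermediate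
7 | ethyl 2-[bis(2,2,2-trifluoroethoxy)phosphoryl]propanoate | CCOC(=O)C(C)P(=O)(OCC(F)(F)F)OCC(F)(F)F | starting material
8 | ethyl (2Z)-2-methyl-3-Cp′-prop-2-enoate | CCOC(=O)/C(C)=C\C1=C(C)CC[C@@]1(O[Si](CC)(CC)CC)C(C)C | intermediate
9 | (2Z)-2-methyl-3-Cp′-prop-2-en-1-ol | OC/C(C)=C\C1=C(C)CC[C@@]1(O[Si](CC)(CC)CC)C(C)C | intermediate
10 | [(1S,2R)-1-methyl-2-Cp′-cyclopropyl]methanol | OC[C@@]1(C)C[C@H]1C1=C(C)CC[C@@]1(O[Si](CC)(CC)CC)C(C)C | intermediate
11 | (1S,2S)-1-methyl-2-Cp′-cyclopropane-1-carbaldehyde | O=C[C@@]1(C)C[C@H]1C1=C(C)CC[C@@]1(O[Si](CC)(CC)CC)C(C)C | intermediate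
12 | 1-[(1S,2R)-1-methyl-2-Cp′-cyclopropyl]ethan-1-ol (carbinol epimers) | CC(O)[C@@]1(C)C[C@H]1C1=C(C)CC[C@@]1(O[Si](CC)(CC)CC)C(C)C | intermediate
13 | 1-[(1S,2S)-1-methyl-2-Cp′-cyclopropyl]ethan-1-one | CC(=O)[C@@]1(C)C[C@H]1C1=C(C)CC[C@@]1(O[Si](CC)(CC)CC)C(C)C | intermediate
14 | cis-divinylcyclopropane, tert-butyldimethyl({1-[(1S,2R)-1-methyl-2-Cp′-cyclopropyl]ethenyl}oxy)silane | C=C(O[Si](C)(C)C(C)(C)C)[C@@]1(C)C[C@H]1C1=C(C)CC[C@@]1(O[Si](CC)(CC)CC)C(C)C | intermediate
15 | hydroazulene diene with C11 silyl enol ether, (3R,8aR) | CC1=C(O[Si](C)(C)C(C)(C)C)C[C@@]2(C)CC[C@@](O[Si](CC)(CC)CC)(C(C)C)C2=CC1 | intermediate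
16 | C4 alkylborane (boron on C4, hydrogen on C5, syn) | CC=1C[C@H](B)[C@@H]2[C@](C)(CC[C@@]2(O[Si](CC)(CC)CC)C(C)C)CC=1O[Si](C)(C)C(C)(C)C | intermediate (not isolated)
17 | C4 alcohol, (3R,3aS,4S,8aR), trans ring fusion | CC=1C[C@H](O)[C@@H]2[C@](C)(CC[C@@]2(O[Si](CC)(CC)CC)C(C)C)CC=1O[Si](C)(C)C(C)(C)C | intermediate
18 | C4 OTBS, C9 OTES, C11 OTBS enol ether | CC=1C[C@H](O[Si](C)(C)C(C)(C)C)[C@@H]2[C@](C)(CC[C@@]2(O[Si](CC)(CC)CC)C(C)C)CC=1O[Si](C)(C)C(C)(C)C | intermediate
19 | enone with C4 OTBS and C9 OTES | CC1=C[C@H](O[Si](C)(C)C(C)(C)C)[C@@H]2[C@](C)(CC[C@@]2(O[Si](CC)(CC)CC)C(C)C)CC1=O | intermediate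
20 | enone with C4 OTBS and free C9 OH | CC1=C[C@H](O[Si](C)(C)C(C)(C)C)[C@@H]2[C@](C)(CC[C@@]2(O)C(C)C)CC1=O | intermediate
21 | 4-hydroxybenzoic acid | OC(=O)c1ccc(O)cc1 | starting material
22 | tert-butyldimethylsilyl 4-(tert-butyldimethylsilyloxy)benzoate | CC(C)(C)[Si](C)(C)OC(=O)c1ccc(O[Si](C)(C)C(C)(C)C)cc1 | intermediate (not isolated)
23 | 4-(tert-butyldimethylsilyloxy)benzoic acid | OC(=O)c1ccc(O[Si](C)(C)C(C)(C)C)cc1 | intermediate
24 | 4-(tert-butyldimethylsilyloxy)benzoyl chloride | ClC(=O)c1ccc(O[Si](C)(C)C(C)(C)C)cc1 | intermediate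
25 | lithium C9 alkoxide of 20 | CC1=C[C@H](O[Si](C)(C)C(C)(C)C)[C@@H]2[C@](C)(CC[C@@]2([O-])C(C)C)CC1=O.[Li+] | intermediate (not isolated)
26 | C9 4-(tert-butyldimethylsilyloxy)benzoate with C4 OTBS | CC1=C[C@H](O[Si](C)(C)C(C)(C)C)[C@@H]2[C@](C)(CC[C@@]2(OC(=O)c2ccc(O[Si](C)(C)C(C)(C)C)cc2)C(C)C)CC1=O | intermediate
27 | (3R,3aS,4S,8aR)-4-hydroxy-6,8a-dimethyl-7-oxo-3-(propan-2-yl)-1,2,3,3a,4,7,8,8a-octahydroazulen-3-yl 4-hydroxybenzoate | CC1=C[C@H](O)[C@@H]2[C@](C)(CC[C@@]2(OC(=O)c2ccc(O)cc2)C(C)C)CC1=O | target

Total step count: 19 (17 in the main line, 2 for acyl chloride 24). Longest linear sequence: 17 steps from 1 (steps 1–15, 18, 19).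

Steps most likely to fail

1. Step 11. The rearrangement may be slow because the C6 methyl points into the boat and the C11 siloxy group crowds the C9 quaternary centre, so that thermal breakdown of the enol ether or one-centre epimerisation of the cyclopropane competes. Fallback: run the ring expansion on the parent vinyl compound and oxidise C11 afterwards. Setting out from 11, Wittig methylenation (Ph3PCH3Br, KOt-Bu, THF) gives the cis-vinyl(cyclopentenyl)cyclopropane F1, which on gentle heating should give the hydroazulene diene F2. 9-BBN should add only to the unhindered C2=C11 alkene with boron on C11, and NaBO3·4H2O then gives the C11 alcohol F3. Dess–Martin oxidation gives the C11 ketone F4, and equilibrating silylation (TBSOTf, Et3N, rt) should favour the more substituted enol ether, which returns to the route at 15.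

2. Step 12. Borane addition may show poor facial selectivity, since one face of C4=C5 carries the angular methyl and the siloxy group and the other the isopropyl group, and the enol ether may be hydroborated as well. Fallback: set C5 by protonation and C4 by epoxidation. Setting out from 15, Pd(OAc)2 gives the linear dienone F5 (C2=C3, C4=C5), and HF·pyridine frees the C9 hydroxyl to give the hydroxy dienone F6, so that no siloxy group can be expelled on reduction. Li in NH3/THF at −78 °C with NH4Cl quench (1,6-reduction, kinetic α-protonation) should give the β,γ-enone F7 with C5–H trans to the angular methyl. mCPBA should epoxidise C3=C4 anti to the angular methyl to give the epoxy ketone F8, and Et3N opens it to the diol enone F9. TBSCl/imidazole silylates only the secondary C4 hydroxyl and returns to the route at 20.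

3. Step 18. The hindered tertiary alkoxide may fail to acylate before silyl migration from the C4 oxygen or enolisation of the enone intervenes. Fallback: deliver the aroyl carbon intramolecularly across the neighbouring C4 and C9 oxygens. Setting out from 19, aqueous HF in MeCN removes both silyl groups to give the diol enone F9. 4-(tert-Butyldimethylsilyloxy)benzaldehyde with HC(OMe)3 and camphorsulfonic acid gives its dimethyl acetal F10, which with F9 forms the six-membered arylidene acetal F11. Oxidative opening (DDQ, CH2Cl2/H2O) is expected, as in ortho ester hydrolyses, to leave the ester on the more hindered tertiary oxygen and give the hydroxy ester F12. Bu4NF/AcOH then comes back to the route at 27.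

Further compounds
F1 | step 11 | cis-vinyl analogue of 14 (vinyl in place of siloxyvinyl) | C=C[C@@]1(C)C[C@H]1C1=C(C)CC[C@@]1(O[Si](CC)(CC)CC)C(C)C
F2 | step 11 | hydroazulene diene without C11 oxygen | CC1=CC[C@@]2(C)CC[C@@](O[Si](CC)(CC)CC)(C(C)C)C2=CC1
F3 | step 11 | C11 alcohol (C2 and C11 epimers) | CC1C(O)C[C@@]2(C)CC[C@@](O[Si](CC)(CC)CC)(C(C)C)C2=CC1
F4 | step 11 | C11 ketone (C2 epimers) | CC1C(=O)C[C@@]2(C)CC[C@@](O[Si](CC)(CC)CC)(C(C)C)C2=CC1
F5 | step 12 | linear dienone with C9 OTES | CC1=CC=C2[C@](C)(CC[C@@]2(O[Si](CC)(CC)CC)C(C)C)CC1=O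
F6 | step 12 | linear dienone with free C9 OH | CC1=CC=C2[C@](C)(CC[C@@]2(O)C(C)C)CC1=O
F7 | step 12 | β,γ-enone (C3=C4) with C5–H trans to the angular methyl | CC1C=C[C@@H]2[C@](C)(CC[C@@]2(O)C(C)C)CC1=O
F8 | step 12 | C3–C4 epoxy ketone | CC1[C@@H]3O[C@@H]3[C@@H]2[C@](C)(CC[C@@]2(O)C(C)C)CC1=O
F9 | step 12 | diol enone (C4 OH, C9 OH) | CC1=C[C@H](O)[C@@H]2[C@](C)(CC[C@@]2(O)C(C)C)CC1=O
F10 | step 18 | 4-(tert-butyldimethylsilyloxy)benzaldehyde dimethyl acetal | COC(OC)c1ccc(O[Si](C)(C)C(C)(C)C)cc1
F11 | step 18 | arylidene acetal spanning the C4 and C9 oxygens | CC1=C[C@H](OC3c4ccc(O[Si](C)(C)C(C)(C)C)cc4)[C@@H]2[C@](C)(CC[C@@]2(O3)C(C)C)CC1=O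
F12 | step 18 | C9 4-(tert-butyldimethylsilyloxy)benzoate with free C4 OH | CC1=C[C@H](O)[C@@H]2[C@](C)(CC[C@@]2(OC(=O)c2ccc(O[Si](C)(C)C(C)(C)C)cc2)C(C)C)CC1=O
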